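**Retrosynthetic overview**

1. Feature: on ring A (the central phenol ring) the side-chain methine carbon is ortho to the phenol oxygen and the side-chain CH2 is benzylic to ring B (the 4-hydroxyphenyl ring of the side chain). The unit O–C(ring A)–C(ring A)–CH(CH3)–CH2 is therefore a ring-opened 3-methyl-2-aryl-2,3-dihydrobenzofuran, and an ortho acetyl carbon plus an O–CH2–(ring B) benzyl ether already contain all of its atoms.
2. 28 ⇐ desilylation ⇐ 27 ⇐ hydrogenolysis of the aryl O–C2 bond of dihydrobenzofuran 26 ⇐ hydrazone 24, by diazoalkane formation and dirhodium-catalysed 1,5 C–H insertion into the OCH2 group (new C3–C2 bond, dihydrofuran ring, methine centre).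
3. 24 ⇐ ketone 23 ⇐ Mitsunobu coupling of phenol 21 with benzyl alcohol 22. The acetyl group is made from an aryl bromide (Stille) only after the oxolane exists, because the Lewis acid/silane reduction would reduce a ketal and endanger the electron-rich benzyl ether.
4. All-cis oxolane 18 ⇐ hemiketal 16 (hydride adds opposite to the three cis substituents of the oxocarbenium ion) ⇐ all-cis lactone 12 + aryllithium 15 (ring C is the 4-hydroxyphenyl ring on the oxolane).
5. 12 ⇐ aldehyde 2 by (Z)-crotylboration (C4, C5), hydroboration, oxidative lactonisation, methylation and kinetic protonation (C3). Ring order: lactone ring (step 4), converted into the oxolane (steps 8 and 9), then the dihydrofuran ring (step 15), which is opened again in step 16.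

Key step: step 15

Rh2(PTAD)4 is used as the enantiomer that leads to the (2R,3S) dihydrobenzofuran 26; the sense of induction for an aryl methyl carbene has to be checked on the model hydrazone lacking the oxolane.

**Route**

Step 1
Reactants: 1 4-hydroxybenzaldehyde
Product: 2 4-(triisopropylsilyloxy)benzaldehyde
Conditions: TIPSCl, imidazole, DMF, rt
Reagents that add atoms: chlorotriisopropylsilane, CC(C)[Si](Cl)(C(C)C)C(C)C
Why: Imidazole-promoted silylation of a phenol is routine, and the bulky TIPS aryl ether is chosen because it should outlast the basic and nucleophilic steps that would strip an aryl TBS ether.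

Step 2
Reactants: 2 4-(triisopropylsilyloxy)benzaldehyde
Product: 4 (1S,2R)-2-methyl-1-[4-(triisopropylsilyloxy)phenyl]but-3-en-1-ol, via borinate ester 3 (not isolated)
Conditions: cis-2-butene, n-BuLi, KOt-Bu, THF, −78 to −45 °C; (−)-Ipc2BOMe, −78 °C; BF3·OEt2; 2, −78 °C; then NaBO3·4H2O, THF–H2O, rt
Reagents that add atoms: cis-2-butene, C/C=C\C
Why: In this Brown (Z)-crotylboration the closed chair transition state translates the Z geometry into the 1,2-syn relationship, the isopinocampheyl groups derived from (+)-α-pinene should direct the crotyl group to the si face of the aldehyde to give the (1S,2R) alcohol, and the mild perborate work-up spares the aryl silyl ether.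

Step 3
Reactants: 4 (1S,2R)-2-methyl-1-[4-(triisopropylsilyloxy)phenyl]but-3-en-1-ol
Product: 6 (1S,2R)-2-methyl-1-[4-(triisopropylsilyloxy)phenyl]butane-1,4-diol, via bis-boron adduct 5 (not isolated)
Conditions: 9-BBN (2.2 equiv), THF, 0 °C to rt; then NaBO3·4H2O, H2O, rt
Reagents that add atoms: sodium perborate, [Na+].[Na+].O[B-]1(O)OO[B-](O)(O)OO1
Why: Anti-Markovnikov hydroboration–oxidation of the terminal alkene with bulky 9-BBN places the hydroxyl on the terminal carbon and touches neither stereocentre.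

Step 4
Reactants: 6 (1S,2R)-2-methyl-1-[4-(triisopropylsilyloxy)phenyl]butane-1,4-diol
Product: 8 (4R,5S)-4-methyl-5-[4-(triisopropylsilyloxy)phenyl]oxolan-2-one (4,5-cis), via lactol 7 (not isolated)
Conditions: TEMPO (0.2 equiv), PhI(OAc)2 (2.5 equiv), CH2Cl2, rt
Reagents that add atoms: none
Why: In this TEMPO/PhI(OAc)2 oxidative lactonisation the oxoammonium species should oxidise the primary alcohol in preference to the secondary one, the hydroxy aldehyde closes to lactol 7 and is oxidised on to the lactone, and the syn diol configuration appears unchanged as the 4,5-cis arrangement.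

Step 5
Reactants: 8 (4R,5S)-4-methyl-5-[4-(triisopropylsilyloxy)phenyl]oxolan-2-one
Product: 10 (3R,4R,5S)-3,4-dimethyl-5-[4-(triisopropylsilyloxy)phenyl]oxolan-2-one (3,4-trans, 4,5-cis), via lithium enolate 9 (not isolated)
Conditions: LiHMDS (1.05 equiv), THF, −78 °C; MeI, −78 °C
Reagents that add atoms: iodomethane, CI
Why: In this lactone enolate alkylation MeI should approach the face opposite to the cis-disposed C4 methyl and C5 aryl groups, which gives the 3,4-trans isomer.

Step 6
Reactants: 10 (3R,4R,5S)-3,4-dimethyl-5-[4-(triisopropylsilyloxy)phenyl]oxolan-2-one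
Product: 12 (3S,4R,5S)-3,4-dimethyl-5-[4-(triisopropylsilyloxy)phenyl]oxolan-2-one (all-cis), via lithium enolate 11 (not isolated)
Conditions: LDA (1.2 equiv), THF, −78 to −40 °C; 2,6-di-tert-butyl-4-methylphenol, THF, −78 °C; aqueous NH4Cl
Reagents that add atoms: none
Why: In this kinetic protonation of a lactone enolate the bulky phenol should deliver the proton to the same open face that MeI used, which pushes the C3 methyl onto the face of the C4 methyl and C5 aryl groups and gives the all-cis lactone against the thermodynamic preference.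

Step 7
Reactants: 13 2-bromo-4-iodophenol
Product: 14 (2-bromo-4-iodophenoxy)(tert-butyl)dimethylsilane
Conditions: TBSCl, imidazole, DMF, rt
Reagents that add atoms: tert-butylchlorodimethylsilane, CC(C)(C)[Si](C)(C)Cl
Why: Phenol silylation gives an ether that tolerates the organolithium and Lewis acid steps and can later be removed selectively in the presence of the TIPS ether on ring C.

Step 8
Reactants: 14 (2-bromo-4-iodophenoxy)(tert-butyl)dimethylsilane; 12 (3S,4R,5S)-3,4-dimethyl-5-[4-(triisopropylsilyloxy)phenyl]oxolan-2-one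
Product: 16 (3S,4R,5S)-2-[3-bromo-4-(tert-butyldimethylsilyloxy)phenyl]-3,4-dimethyl-5-[4-(triisopropylsilyloxy)phenyl]oxolan-2-ol (hemiketal, both C2 epimers), via aryllithium 15 (not isolated)
Conditions: 14 (1.3 equiv), n-BuLi (1.25 equiv), THF, −78 °C, 10 min; 12, −78 °C; aqueous NH4Cl at −78 °C
Reagents that add atoms: none
Why: Iodine–lithium exchange is far faster than bromine–lithium exchange, so only the carbon para to the silyloxy group is lithiated, and 1,2-addition of the aryllithium to the γ-lactone at −78 °C stops at the lithium hemiketal, which is quenched cold so that C3 next to the masked ketone is not epimerised.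

Step 9
Reactants: 16 (3S,4R,5S)-2-[3-bromo-4-(tert-butyldimethylsilyloxy)phenyl]-3,4-dimethyl-5-[4-(triisopropylsilyloxy)phenyl]oxolan-2-ol
Product: 18 (2R,3S,4R,5S)-2-[3-bromo-4-(tert-butyldimethylsilyloxy)phenyl]-3,4-dimethyl-5-[4-(triisopropylsilyloxy)phenyl]oxolane (all-cis), via oxocarbenium ion 17 (not isolated)
Conditions: Et3SiH (5 equiv), BF3·OEt2 (2 equiv), CH2Cl2, −78 °C; Et3N, then aqueous NaHCO3 at −78 °C
Reagents that add atoms: none
Why: In this ionic reduction of a hemiketal the silane should deliver hydride to the face of the cyclic oxocarbenium ion opposite to the C3 methyl, C4 methyl and C5 aryl groups, which places the new aryl group cis to all three and sets C2 as R, while the low temperature and the silane being present before the Lewis acid should prevent C3 epimerisation through the enol ether and ring A carries only a bromine and a silyl ether that are inert here.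

Step 10
Reactants: 18 (2R,3S,4R,5S)-2-[3-bromo-4-(tert-butyldimethylsilyloxy)phenyl]-3,4-dimethyl-5-[4-(triisopropylsilyloxy)phenyl]oxolane
Product: 20 1-{2-(tert-butyldimethylsilyloxy)-5-[(2R,3S,4R,5S)-3,4-dimethyl-5-(4-triisopropylsilyloxyphenyl)oxolan-2-yl]phenyl}ethan-1-one, via enol ether 19 (not isolated)
Conditions: tributyl(1-ethoxyvinyl)stannane (1.5 equiv), PdCl2(PPh3)2 (5 mol %), toluene, 100 °C; then 1 M aqueous HCl, THF, 0 °C to rt
Reagents that add atoms: tributyl(1-ethoxyvinyl)stannane, CCCC[Sn](CCCC)(CCCC)C(=C)OCC; water, O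
Why: Stille coupling of the aryl bromide with an acetyl anion equivalent, followed by mild acid hydrolysis of the α-ethoxystyrene, installs the acetyl group after the Lewis acid step under conditions that leave the oxolane and both silyl ethers alone.

Step 11
Reactants: 20 1-{2-(tert-butyldimethylsilyloxy)-5-[(2R,3S,4R,5S)-3,4-dimethyl-5-(4-triisopropylsilyloxyphenyl)oxolan-2-yl]phenyl}ethan-1-one
Product: 21 1-{2-hydroxy-5-[(2R,3S,4R,5S)-3,4-dimethyl-5-(4-triisopropylsilyloxyphenyl)oxolan-2-yl]phenyl}ethan-1-one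
Conditions: K2CO3 (0.5 equiv), MeOH–THF, 0 °C
Reagents that add atoms: none
Why: In this base-promoted methanolysis of an aryl silyl ether the TBS ether ortho to the acetyl group has the better phenoxide leaving group and the smaller silicon substituents, so it should be cleaved well before the TIPS ether of ring C.

Step 12
Reactants: 2 4-(triisopropylsilyloxy)benzaldehyde
Product: 22 [4-(triisopropylsilyloxy)phenyl]methanol
Conditions: NaBH4, MeOH, 0 °C
Reagents that add atoms: none
Why: Borohydride reduction of an aromatic aldehyde to the benzyl alcohol is routine and does not affect the aryl silyl ether at 0 °C.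

Step 13
Reactants: 21 1-{2-hydroxy-5-[(2R,3S,4R,5S)-3,4-dimethyl-5-(4-triisopropylsilyloxyphenyl)oxolan-2-yl]phenyl}ethan-1-one; 22 [4-(triisopropylsilyloxy)phenyl]methanol
Product: 23 1-{5-[(2R,3S,4R,5S)-3,4-dimethyl-5-(4-triisopropylsilyloxyphenyl)oxolan-2-yl]-2-[4-(triisopropylsilyloxy)benzyloxy]phenyl}ethan-1-one
Conditions: PPh3, DIAD, THF, 0 °C to rt
Reagents that add atoms: none
Why: Mitsunobu etherification joins the acidic ortho-acyl phenol to the primary benzylic alcohol under neutral conditions, which avoids a labile 4-silyloxybenzyl halide and base-induced silyl migration.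

Step 14
Reactants: 23 1-{5-[(2R,3S,4R,5S)-3,4-dimethyl-5-(4-triisopropylsilyloxyphenyl)oxolan-2-yl]-2-[4-(triisopropylsilyloxy)benzyloxy]phenyl}ethan-1-one
Product: 24 hydrazone of 23, 1-{5-[(2R,3S,4R,5S)-3,4-dimethyl-5-(4-triisopropylsilyloxyphenyl)oxolan-2-yl]-2-[4-(triisopropylsilyloxy)benzyloxy]phenyl}ethan-1-one hydrazone
Conditions: N2H4·H2O (10 equiv), AcOH (cat.), EtOH, 60 °C
Reagents that add atoms: hydrazine, NN
Why: Acid-catalysed condensation of an aryl methyl ketone with a large excess of hydrazine gives the N-unsubstituted hydrazone and suppresses azine formation, and the TIPS ethers should tolerate the weakly basic medium.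

Step 15
Reactants: 24 hydrazone of 23
Product: 26 (2R,3S)-5-[(2R,3S,4R,5S)-3,4-dimethyl-5-(4-triisopropylsilyloxyphenyl)oxolan-2-yl]-3-methyl-2-[4-(triisopropylsilyloxy)phenyl]-2,3-dihydro-1-benzofuran (cis at C2/C3), via diazoalkane 25 (not isolated)
Conditions: MnO2 (8 equiv), CH2Cl2, 0 °C; filtered cold into Rh2(PTAD)4 (1 mol %, enantiomer as required for 26; PTAD = (1-adamantyl)(N-phthalimido)acetate), CH2Cl2, −40 to 0 °C
Reagents that add atoms: none
Why: MnO2 dehydrogenates the hydrazone to aryl methyl diazoalkane 25, which the dirhodium tetracarboxylate converts with loss of N2 into a carbene that carries only donor groups (ring A and methyl) and is therefore selective for an activated C–H bond. The closest known reaction type is the enantioselective intramolecular C–H insertion of donor/donor rhodium carbenes, generated from hydrazones, into benzylic ethers to give 2,3-disubstituted dihydrobenzofurans. The carbene carbon inserts into one of the two OCH2 hydrogens of the 4-silyloxybenzyl ether through a concerted, hydride-transfer-like three-centre transition state, a 1,5-insertion that forms the C3–C2 bond and closes the five-membered dihydrofuran ring onto ring A. The C3 methine (S in 26, the R centre of the target side chain) is fixed by the carbene face that the chiral carboxylate ligands leave open to the C–H bond, and C2 follows from the compact cyclic transition state, which should place aryl and methyl cis; C2 is erased in step 16, so only catalyst control at C3 counts, and the remote oxolane centres cannot influence it. The step needs insertion to win over the 1,2-hydride shift from the methyl group and over azine formation, which the hydridic C–H bond (ether oxygen plus para-silyloxy group of ring B), the low temperature, the bulky carboxylates and the cold delivery of the diazoalkane to the catalyst should secure. No other C–H bond can reach the carbene through a five-membered ring-forming geometry.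

Step 16
Reactants: 26 (2R,3S)-5-[(2R,3S,4R,5S)-3,4-dimethyl-5-(4-triisopropylsilyloxyphenyl)oxolan-2-yl]-3-methyl-2-[4-(triisopropylsilyloxy)phenyl]-2,3-dihydro-1-benzofuran
Product: 27 4-[(2R,3S,4R,5S)-3,4-dimethyl-5-(4-triisopropylsilyloxyphenyl)oxolan-2-yl]-2-[(2R)-1-(4-triisopropylsilyloxyphenyl)propan-2-yl]phenol
Conditions: H2 (3 atm), Pd(OH)2/C, EtOAc–EtOH, rt, stopped at full conversion of 26
Reagents that add atoms: none
Why: Catalytic hydrogenolysis of a benzylic aryl ether should cleave the O–C2 bond, whose leaving group is a phenoxide and whose carbon carries the electron-rich ring B, faster than the benzylic dialkyl ether bonds of the oxolane, and it turns C2 into the CH2 group without touching the C3 methine.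

Step 17
Reactants: 27 4-[(2R,3S,4R,5S)-3,4-dimethyl-5-(4-triisopropylsilyloxyphenyl)oxolan-2-yl]-2-[(2R)-1-(4-triisopropylsilyloxyphenyl)propan-2-yl]phenol
Product: 28 4-[(2R,3S,4R,5S)-5-(4-hydroxyphenyl)-3,4-dimethyloxolan-2-yl]-2-[(2R)-1-(4-hydroxyphenyl)propan-2-yl]phenol (CNP0232576.2)
Conditions: tetrabutylammonium fluoride (3 equiv), AcOH (3 equiv), THF, 0 °C to rt
Reagents that add atoms: none
Why: Fluoride-mediated desilylation removes both aryl TIPS groups, and the acetic acid buffer keeps the electron-rich triphenol from standing as phenoxides.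

**Compound list**

1 | 4-hydroxybenzaldehyde | O=Cc1ccc(O)cc1 | starting material
2 | 4-(triisopropylsilyloxy)benzaldehyde | O=Cc1ccc(O[Si](C(C)C)(C(C)C)C(C)C)cc1 | intermediate
3 | (1S,2R)-2-methyl-1-[4-(triisopropylsilyloxy)phenyl]but-3-en-1-yl diisopinocampheylborinate | C=C[C@@H](C)[C@H](OB([C@@H]1C[C@@H]2C[C@@H](C2(C)C)[C@H]1C)[C@@H]1C[C@@H]2C[C@@H](C2(C)C)[C@H]1C)c1ccc(O[Si](C(C)C)(C(C)C)C(C)C)cc1 | intermediate
4 | (1S,2R)-2-methyl-1-[4-(triisopropylsilyloxy)phenyl]but-3-en-1-ol | C=C[C@@H](C)[C@H](O)c1ccc(O[Si](C(C)C)(C(C)C)C(C)C)cc1 | intermediate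
5 | bis(9-BBN) adduct of 4 (O-borinate at C1, B-alkyl at C4) | C1CCC2CCCC1B2CC[C@@H](C)[C@H](OB1C2CCCC1CCC2)c1ccc(O[Si](C(C)C)(C(C)C)C(C)C)cc1 | intermediate
6 | (1S,2R)-2-methyl-1-[4-(triisopropylsilyloxy)phenyl]butane-1,4-diol | OCC[C@@H](C)[C@H](O)c1ccc(O[Si](C(C)C)(C(C)C)C(C)C)cc1 | intermediate
7 | (4R,5S)-4-methyl-5-[4-(triisopropylsilyloxy)phenyl]oxolan-2-ol (lactol) | C[C@@H]1CC(O)O[C@@H]1c1ccc(O[Si](C(C)C)(C(C)C)C(C)C)cc1 | intermediate
8 | (4R,5S)-4-methyl-5-[4-(triisopropylsilyloxy)phenyl]oxolan-2-one | C[C@@H]1CC(=O)O[C@@H]1c1ccc(O[Si](C(C)C)(C(C)C)C(C)C)cc1 | intermediate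
9 | lithium enolate of 8 | C[C@@H]1C=C(O[Li])O[C@@H]1c1ccc(O[Si](C(C)C)(C(C)C)C(C)C)cc1 | intermediate
10 | (3R,4R,5S)-3,4-dimethyl-5-[4-(triisopropylsilyloxy)phenyl]oxolan-2-one | C[C@@H]1[C@@H](C)C(=O)O[C@@H]1c1ccc(O[Si](C(C)C)(C(C)C)C(C)C)cc1 | intermediate
11 | lithium enolate of 10 | C[C@@H]1C(C)=C(O[Li])O[C@@H]1c1ccc(O[Si](C(C)C)(C(C)C)C(C)C)cc1 | intermediate
12 | (3S,4R,5S)-3,4-dimethyl-5-[4-(triisopropylsilyloxy)phenyl]oxolan-2-one (all-cis) | C[C@@H]1[C@H](C)C(=O)O[C@@H]1c1ccc(O[Si](C(C)C)(C(C)C)C(C)C)cc1 | intermediate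
13 | 2-bromo-4-iodophenol | Oc1ccc(I)cc1Br | starting material
14 | (2-bromo-4-iodophenoxy)(tert-butyl)dimethylsilane | CC(C)(C)[Si](C)(C)Oc1ccc(I)cc1Br | intermediate
15 | [3-bromo-4-(tert-butyldimethylsilyloxy)phenyl]lithium | [Li]c1ccc(O[Si](C)(C)C(C)(C)C)c(Br)c1 | intermediate
16 | (3S,4R,5S)-2-[3-bromo-4-(tert-butyldimethylsilyloxy)phenyl]-3,4-dimethyl-5-[4-(triisopropylsilyloxy)phenyl]oxolan-2-ol | C[C@@H]1[C@H](C)C(O)(c2ccc(O[Si](C)(C)C(C)(C)C)c(Br)c2)O[C@@H]1c1ccc(O[Si](C(C)C)(C(C)C)C(C)C)cc1 | intermediate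
17 | 2-aryl oxocarbenium ion derived from 16 | C[C@@H]1[C@H](C)C(c2ccc(O[Si](C)(C)C(C)(C)C)c(Br)c2)=[O+][C@@H]1c1ccc(O[Si](C(C)C)(C(C)C)C(C)C)cc1 | intermediate
18 | (2R,3S,4R,5S)-2-[3-bromo-4-(tert-butyldimethylsilyloxy)phenyl]-3,4-dimethyl-5-[4-(triisopropylsilyloxy)phenyl]oxolane | C[C@@H]1[C@H](C)[C@H](c2ccc(O[Si](C)(C)C(C)(C)C)c(Br)c2)O[C@@H]1c1ccc(O[Si](C(C)C)(C(C)C)C(C)C)cc1 | intermediate
19 | 1-ethoxyvinyl arene from 18 (enol ether) | C[C@@H]1[C@H](C)[C@H](c2ccc(O[Si](C)(C)C(C)(C)C)c(C(=C)OCC)c2)O[C@@H]1c1ccc(O[Si](C(C)C)(C(C)C)C(C)C)cc1 | intermediate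
20 | 1-{2-(tert-butyldimethylsilyloxy)-5-[(2R,3S,4R,5S)-3,4-dimethyl-5-(4-triisopropylsilyloxyphenyl)oxolan-2-yl]phenyl}ethan-1-one | C[C@@H]1[C@H](C)[C@H](c2ccc(O[Si](C)(C)C(C)(C)C)c(C(C)=O)c2)O[C@@H]1c1ccc(O[Si](C(C)C)(C(C)C)C(C)C)cc1 | intermediate
21 | 1-{2-hydroxy-5-[(2R,3S,4R,5S)-3,4-dimethyl-5-(4-triisopropylsilyloxyphenyl)oxolan-2-yl]phenyl}ethan-1-one | C[C@@H]1[C@H](C)[C@H](c2ccc(O)c(C(C)=O)c2)O[C@@H]1c1ccc(O[Si](C(C)C)(C(C)C)C(C)C)cc1 | intermediate
22 | [4-(triisopropylsilyloxy)phenyl]methanol | OCc1ccc(O[Si](C(C)C)(C(C)C)C(C)C)cc1 | intermediate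
23 | 1-{5-[(2R,3S,4R,5S)-3,4-dimethyl-5-(4-triisopropylsilyloxyphenyl)oxolan-2-yl]-2-[4-(triisopropylsilyloxy)benzyloxy]phenyl}ethan-1-one | C[C@@H]1[C@H](C)[C@H](c2ccc(OCc3ccc(O[Si](C(C)C)(C(C)C)C(C)C)cc3)c(C(C)=O)c2)O[C@@H]1c1ccc(O[Si](C(C)C)(C(C)C)C(C)C)cc1 | intermediate
24 | hydrazone of 23 | C[C@@H]1[C@H](C)[C@H](c2ccc(OCc3ccc(O[Si](C(C)C)(C(C)C)C(C)C)cc3)c(C(C)=NN)c2)O[C@@H]1c1ccc(O[Si](C(C)C)(C(C)C)C(C)C)cc1 | intermediate
25 | 1-diazoethyl arene from 24 | C[C@@H]1[C@H](C)[C@H](c2ccc(OCc3ccc(O[Si](C(C)C)(C(C)C)C(C)C)cc3)c(C(C)=[N+]=[N-])c2)O[C@@H]1c1ccc(O[Si](C(C)C)(C(C)C)C(C)C)cc1 | intermediate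
26 | (2R,3S)-5-[(2R,3S,4R,5S)-3,4-dimethyl-5-(4-triisopropylsilyloxyphenyl)oxolan-2-yl]-3-methyl-2-[4-(triisopropylsilyloxy)phenyl]-2,3-dihydro-1-benzofuran | C[C@@H]1[C@H](C)[C@H](c2ccc3c(c2)[C@H](C)[C@H](c2ccc(O[Si](C(C)C)(C(C)C)C(C)C)cc2)O3)O[C@@H]1c1ccc(O[Si](C(C)C)(C(C)C)C(C)C)cc1 | intermediate
27 | 4-[(2R,3S,4R,5S)-3,4-dimethyl-5-(4-triisopropylsilyloxyphenyl)oxolan-2-yl]-2-[(2R)-1-(4-triisopropylsilyloxyphenyl)propan-2-yl]phenol | C[C@@H]1[C@H](C)[C@H](c2ccc(O)c([C@H](C)Cc3ccc(O[Si](C(C)C)(C(C)C)C(C)C)cc3)c2)O[C@@H]1c1ccc(O[Si](C(C)C)(C(C)C)C(C)C)cc1 | intermediate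
28 | 4-[(2R,3S,4R,5S)-5-(4-hydroxyphenyl)-3,4-dimethyloxolan-2-yl]-2-[(2R)-1-(4-hydroxyphenyl)propan-2-yl]phenol | C[C@@H]1[C@H](C)[C@H](c2ccc(O)c([C@H](C)Cc3ccc(O)cc3)c2)O[C@@H]1c1ccc(O)cc1 | target

**Step count**

Total steps: 17. Longest linear sequence: 15 steps (1–6, 8–11, 13–17); steps 7 and 12 are side branches.

**Steps most likely to fail**

Step 15. The carbene may be lost through 1,2-hydride shift from its methyl group to a vinyl arene, the diazoalkane may couple to the azine before it meets the catalyst, or the catalyst may discriminate the carbene faces poorly. Because the oxolane is a single enantiomer, the last of these would show as a mixture of separable diastereomers.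

Fallback, from 18 back to the route at 28: the methine is set instead by asymmetric hydrogenation of a trisubstituted stilbene.
- Commercial (4-iodophenoxy)triisopropylsilane is coupled with propyne (PdCl2(PPh3)2, CuI, Et3N) to give triisopropyl[4-(prop-1-yn-1-yl)phenoxy]silane F1.
- Copper-catalysed syn-hydroboration (CuCl, Xantphos, NaOt-Bu cat., B2pin2, MeOH, THF) places boron on the methyl-bearing carbon and gives the (Z)-alkenylboronate F2.
- Suzuki–Miyaura coupling of F2 with bromide 18 (Pd(dppf)Cl2, K3PO4, dioxane–H2O, 80 °C) gives, with retention of alkene geometry, the (E)-α-methylstilbene F3; loss of the ring A silyl group here would be harmless.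
- Iridium-catalysed asymmetric hydrogenation ([Ir(cod)(L)]BArF, L = 4-tert-butyl-2-[2-(di-o-tolylphosphanyl)phenyl]-4,5-dihydrooxazole, H2 50 bar, CH2Cl2), with the ligand enantiomer chosen for the (R) methine, gives the saturated tris-silyl ether F4.
- Tetrabutylammonium fluoride then removes all three silyl groups and gives 28.

Step 16. Hydrogenolysis may not distinguish the aryl benzylic ether from the two benzylic C–O bonds of the strained all-cis oxolane, so that the oxolane opens, or the cyclic secondary ether may resist until forcing conditions erase the difference.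

Fallback, from 26 back to the route at 28: the order of the last two operations is reversed and the ring is opened by base.
- Buffered desilylation (tetrabutylammonium fluoride, AcOH, THF) gives the bisphenol dihydrobenzofuran F5.
- With NaBH4 in aqueous NaOH–EtOH at 50 °C the ring B phenoxide should expel the ring A phenoxide to give the para-quinone methide F6 (not isolated), which borohydride reduces at the exocyclic carbon to the CH2 group of 28.
- The oxolane could open this way only by expelling an alkoxide, which is far slower.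
- Hydride trapping has to outrun tautomerisation of the quinone methide, which would erase the methine.

Step 6. Protonation of enolate 11 may show poor facial selectivity, or enolisation of the hindered C3–H may be incomplete, so that 10 is returned and the all-cis lactone has to be separated from its epimer.

Fallback, from 8 back to the route at 12: the C3 hydrogen is delivered to an exocyclic alkene instead of to an enolate.
- The enolate of 8 (LDA, THF, −78 °C) is treated with dimethylmethylideneammonium iodide to give the Mannich base F7.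
- Quaternisation with MeI and elimination with NaHCO3 give the α-methylene lactone F8.
- Hydrogenation (H2, RhCl(PPh3)3, benzene–EtOH) from the face opposite to the C4 methyl and C5 aryl groups gives 12.

**Further compounds**

F1 | step 15 | triisopropyl[4-(prop-1-yn-1-yl)phenoxy]silane | CC#Cc1ccc(O[Si](C(C)C)(C(C)C)C(C)C)cc1
F2 | step 15 | 4,4,5,5-tetramethyl-2-[(Z)-1-(4-triisopropylsilyloxyphenyl)prop-1-en-2-yl]-1,3,2-dioxaborolane | C/C(B1OC(C)(C)C(C)(C)O1)=C\c1ccc(O[Si](C(C)C)(C(C)C)C(C)C)cc1
F3 | step 15 | (2R,3S,4R,5S)-2-{4-(tert-butyldimethylsilyloxy)-3-[(E)-1-(4-triisopropylsilyloxyphenyl)prop-1-en-2-yl]phenyl}-3,4-dimethyl-5-[4-(triisopropylsilyloxy)phenyl]oxolane | C[C@@H]1[C@H](C)[C@H](c2ccc(O[Si](C)(C)C(C)(C)C)c(/C(C)=C/c3ccc(O[Si](C(C)C)(C(C)C)C(C)C)cc3)c2)O[C@@H]1c1ccc(O[Si](C(C)C)(C(C)C)C(C)C)cc1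
F4 | step 15 | (2R,3S,4R,5S)-2-{4-(tert-butyldimethylsilyloxy)-3-[(2R)-1-(4-triisopropylsilyloxyphenyl)propan-2-yl]phenyl}-3,4-dimethyl-5-[4-(triisopropylsilyloxy)phenyl]oxolane | C[C@@H]1[C@H](C)[C@H](c2ccc(O[Si](C)(C)C(C)(C)C)c([C@H](C)Cc3ccc(O[Si](C(C)C)(C(C)C)C(C)C)cc3)c2)O[C@@H]1c1ccc(O[Si](C(C)C)(C(C)C)C(C)C)cc1
F5 | step 16 | 4-{(2R,3S)-5-[(2R,3S,4R,5S)-5-(4-hydroxyphenyl)-3,4-dimethyloxolan-2-yl]-3-methyl-2,3-dihydro-1-benzofuran-2-yl}phenol | C[C@@H]1[C@H](C)[C@H](c2ccc3c(c2)[C@H](C)[C@H](c2ccc(O)cc2)O3)O[C@@H]1c1ccc(O)cc1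
F6 | step 16 | para-quinone methide from F5, 4-{(2R)-2-[2-hydroxy-5-((2R,3S,4R,5S)-5-(4-hydroxyphenyl)-3,4-dimethyloxolan-2-yl)phenyl]propylidene}cyclohexa-2,5-dien-1-one | C[C@@H]1[C@H](C)[C@H](c2ccc(O)c([C@H](C)C=C3C=CC(=O)C=C3)c2)O[C@@H]1c1ccc(O)cc1
F7 | step 6 | 3,4-trans-3-[(dimethylamino)methyl]-4-methyl-5-[4-(triisopropylsilyloxy)phenyl]oxolan-2-one (4R,5S; aminomethyl group opposite to the C4 methyl) | C[C@@H]1[C@@H](CN(C)C)C(=O)O[C@@H]1c1ccc(O[Si](C(C)C)(C(C)C)C(C)C)cc1
F8 | step 6 | (4R,5S)-4-methyl-3-methylidene-5-[4-(triisopropylsilyloxy)phenyl]oxolan-2-one | C[C@@H]1C(=C)C(=O)O[C@@H]1c1ccc(O[Si](C(C)C)(C(C)C)C(C)C)cc1
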